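# Proposed total synthesis of CNP0039487.1 (54)

## The problem

The target 54 is a trimer of three 24-nor-friedelane units held together only by two 1,4-dioxane rings. O2′ and O3′ of the aromatic ring A of unit B bridge C3 (a hemiketal) and C4 (a fully substituted ether carbon) of the quinoid ring A of unit A. O2″ and O3″ of unit C bridge C6′ and C7′ of ring B of unit B. Units A and B have the skeleton and the C20 ester of pristimerin, but unit C is a different hydrocarbon: its ring E carries the ester on quaternary C19″, next to C18″–H and close to the quaternary centres C17″ and C13″.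

Of the 24 stereocentres, twelve (C9, C13, C14, C17, C18 and C20 of units A and B) can be taken from pristimerin. Twelve have to be made: seven in unit C, C6′, C7′ and C8′ at the B–C junction, and C3 and C4 at the A–B junction. In unit C the chain of control has to run from C17″ (catalyst) to C22″ (reagent) and C18″/C13″ (substrate), then to C19″, and last to C14″, C8″ and C9″ in the closure of rings B and C.

At the B–C junction both oxygens are on the β face, syn to the axial methyl groups on C9′ and C14′. No external reagent will approach that face, so the oxygens have to be placed indirectly.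

The dienone hemiketal of unit A, the benzylic C6′–O bond, the catechols and their o-quinones will not survive strong acid, base, hydride or Lewis acid. Unit A must therefore be attached last, and unit C must be complete before it meets unit B.

The key step is possible because C19″ and C22″ are both α substituents on adjacent ring D carbons (C18″ and C17″), and C20″–C21″–C22″ is a three-carbon unit. Tying the C22″ oxygen to the C19″ carboxyl gives a cis-fused six-membered lactone whose C22″ vinyl group lies over the C19″ enolate carbon.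

## Retrosynthesis

**54 ⇒ 52 + 41.** The bonds C3–O2′ and C4–O3′ are cut first, because the hemiketal dienone they create is the most fragile part of the molecule. Joining A to B earlier would expose it to the acid and silane needed at the B–C junction. The cut leaves the dimer catechol 52 and pristimerin 41, which can be bought. The forward reaction is oxidation of 52 to o-quinone 53 and an inverse-demand hetero-Diels–Alder addition across the enol C3=C4 of 41. It must join C4 to O3′ and C3 to O2′ on the α face.

**52 ⇒ 51 ⇒ 50 ⇒ 49 ⇒ 48 + 40.** The bonds C6′–O2″ and C7′–O3″ are cut. A direct cycloaddition of the o-quinone of 40 to a C6′=C7′ styrene would be shorter, but it would put both oxygens on the open α face, the wrong one. Instead the oxygens are introduced at the ketone and bromide level and the two hydrogens are delivered from the α face. Bromo ketone 48 and catechol 40 give aryloxy ketone 49, cyclodehydration gives benzodioxin 50, and ionic hydrogenation gives 51. The precursors are two monomers. The forward sequence needs the less hindered O2″ to attack C6′, and α-face protonation and hydride transfer.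

**48 ⇒ 46 ⇒ 45 ⇒ 43 ⇒ 42 ⇒ 41.** No skeletal bond is cut. The C7′ ketone and the 8′α hydrogen come from hydroboration of the C7=C8 alkene of pristimerol bis-silyl ether 43, and pristimerol 42 comes from reduction of 41. This uses the same purchased triterpenoid for units A and B.

**40 ⇒ 39 ⇒ 38.** The bonds C8″–C14″ and C9″–C10″ are cut (rings C and B). The arene and the (E)-alkene so released are flat, and all the difficult centres stay in the D/E bicycle. The forward cationic bicyclization must start only at C14, so a tertiary silyl ether is ionised there. Protonating a ring D alkene would compete with protonation of the chain alkene, which closes a tetralin. The closure must pass through a chair and give the trans C/D fusion.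

**38 ⇒ 28 + 36.** The bond C9″–C11″ is cut. An sp3–sp2 Negishi coupling makes this bond with retention of the alkene geometry, which an olefination at C8″=C9″ would not guarantee. Vinyl iodide 36 comes from alkyne 34, itself from aryl iodide 30 and iodide 32 (from 29 and 31).

**28 ⇒ 27 ⇒ 26 ⇒ 25 ⇒ 24 ⇒ 23 ⇒ 22.** These are functional group changes on the D/E bicycle: C11–I from the silyl ether, the C14 oxygen by hydration of C14=C15, saturation of C21=C22, and the methyl ester. They lead back to acid 22, the product of the key step.

**22 ⇒ 19 (key disconnection).** The bond C19–C20 is cut and C22 is reconnected through oxygen to the carboxyl carbon, giving vinyl lactone 19. Enolate alkylation at C19 would have to form a quaternary centre next to C18–H and between two quaternary carbons with no control of its configuration. The [3,3] shift forms the same bond intramolecularly and copies the C22 carbinol configuration into C19. Lactone 19 has one ring fewer and its C19 is a simple enolisable methine.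

**19 ⇒ 18 ⇒ 17 ⇒ 14 ⇒ 12.** The C14 methyl group is traced to the C14 ketone via enol triflate 18. The bonds C18–C19 and C12–C13 are then cut together: an intramolecular Michael addition of the propanoate to the enone closes the lactone cis, and the enolate is alkylated trans to C19. The precursor 12 is monocyclic with two stereocentres.

**12 ⇒ 10 ⇒ 8 ⇒ 7 ⇒ 6.** The ester bond and C22–C21 are cut. The allylic alcohol 10 comes from aldehyde 8 by reagent-controlled vinylation, because the quaternary C17 next to the formyl group offers little substrate bias.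

**6 ⇒ 3 + 4; 3 ⇒ 2 ⇒ 1.** The bonds C13=C18 and C15–C16 are cut (Robinson annulation of aldehyde 3 with ethyl vinyl ketone 4). An amine catalyst sets C17, the first stereocentre.

## Roads not taken

**Alternative 1:** Transannular radical closure. The cut is C13–C14 of a C20-ester unit. In the forward step an iron hydride (Fe(acac)3, PhSiH3) would transfer a hydrogen atom to a C13 exocyclic methylene inside a ten-membered ring, and the tertiary C13 radical would add across the ring to C14 of an (E)-enone, giving the 16-oxo dimethyl ether A1.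
- Merits: it makes the vicinal quaternary centres C13 and C14 in one neutral step, and it would free units A and B from the supply of a natural product.
- Weak points for this target: A1 belongs to the C20-ester series, so it serves units A and B, which the chosen plan buys with twelve stereocentres in place. It does nothing for C19″ of unit C. It needs a ten-membered ring with a defined enone geometry and five preset centres, and the facial outcome at both new quaternary carbons rests on the conformation of that ring. The 16-ketone must then be removed.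
- Comparison: Alternative 1 is better at C13/C14. The chosen plan sets C14″ in a cationic closure whose facial control is less predictable. Against this the chosen plan has far fewer steps and a stereospecific answer to C19″.

**Alternative 2:** Catalytic quinone Diels–Alder reaction. The cuts are C17–C22 and C18–C19. A cationic chiral oxazaborolidine would catalyse the endo addition of 2-(trimethylsilyloxy)buta-1,3-diene A2 to the methyl-bearing alkene of 2-methoxy-5-methyl-1,4-benzoquinone A3, giving the cis-fused enedione silyl enol ether A4.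
- Merits: C17 and C18 are set together, cis, in one catalytic step of a well-established type, and both the diene A2 and the quinone A3 are simple achiral compounds.
- Weak points for this target: the enol ether oxygen that the diene A2 brings into A4 sits where a C20 substituent belongs. Unit C needs a quaternary ester at C19″, which would then have to be made by alkylation next to the ring fusion, the uncontrolled step that the lactone Claisen avoids. Ring D of A4, which stems from the quinone A3, also needs C13, C14 and the side chain added by relay.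
- Comparison: for the absolute configuration of C17/C18, Alternative 2 is more reliable than the amine-catalysed annulation of a dialkyl aldehyde and the reagent-controlled vinylation used here. The chosen plan offers in return a direct transfer of chirality from C22″ to C19″ and a ring D that already carries the C13 side chain.

**Alternative 3:** Dioxane diene benzannulation. The cuts are C1″–C10″ and C4″–C5″. An exocyclic 1,3-diene on the dioxane ring already fused to C6′/C7′ of unit B would add (Et2AlCl) to the C5″=C10″ enone double bond of rings B to E of unit C, and DDQ would aromatise the adduct to the 6″-oxo dimer A5.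
- Merits: the two ether bonds are made before ring A of unit C exists, so which oxygen goes to which carbon is fixed by construction. No o-quinone or free catechol of unit C is needed.
- Weak points for this target: the cis-β,β dioxane on unit B still has to be made, so the hardest stereochemical problem is only moved. The exocyclic diene is prone to isomerise into the ring. The dienophile is a tetrasubstituted enone. DDQ and the later removal of the 6″-ketone must spare two benzylic ethers.
- Comparison: in regiochemistry Alternative 3 is better. The chosen plan relies on the steric difference between O2″ and O3″ of 40 in an SN2 step. The chosen plan offers in return reactions of established types and a free choice of when unit C is completed.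

Key step: step 14

## Conventions and assumption

- Atoms carry friedelane numbers: unprimed in unit A, primed in unit B, double-primed in unit C (primes are dropped in fragments of unit C). β is the face of the C17 methyl group.
- Assumption: pristimerin (41) is a commercial natural product (also obtainable from commercial celastrol by O-methylation). It is taken as the source of units A and B. Unit C is built from simple materials.

## Steps

Step 1
Reactants: 1 methyl 3-hydroxy-2-methylpropanoate (racemic)
Product: 2 methyl 3-[(tert-butyldimethylsilyl)oxy]-2-methylpropanoate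
Conditions: TBSCl, imidazole, CH2Cl2, 0 °C → rt
Reagents that add atoms: tert-butyldimethylsilyl chloride, CC(C)(C)[Si](C)(C)Cl
Why: Silylation of a primary alcohol; the stereocentre is lost in step 3, so racemic material suffices.

Step 2
Reactants: 2 methyl 3-[(tert-butyldimethylsilyl)oxy]-2-methylpropanoate
Product: 3 3-[(tert-butyldimethylsilyl)oxy]-2-methylpropanal
Conditions: DIBAL-H (1.05 equiv), CH2Cl2, −78 °C; aq. potassium sodium tartrate
Reagents that add atoms: none
Why: Partial reduction of an ester to the aldehyde through the stable aluminium hemiacetal at low temperature.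

Step 3
Reactants: 3 3-[(tert-butyldimethylsilyl)oxy]-2-methylpropanal; 4 ethyl vinyl ketone
Product: 6 (4R)-4-{[(tert-butyldimethylsilyl)oxy]methyl}-2,4-dimethylcyclohex-2-en-1-one, via keto aldehyde Michael adduct 5 (not isolated)
Conditions: N-(4-dodecylphenylsulfonyl)pyrrolidine-2-carboxamide (20 mol%, enantiomer chosen for the (4R) enone), 4 Å MS, ClCH2CH2Cl, rt; then KOH (cat.), MeOH, 0 °C
Reagents that add atoms: none
Why: Amine-catalysed Robinson annulation (enamine Michael addition, then aldol condensation). Both enantiomers of 3 give the same enamine, whose geometry keeps CH2OTBS away from nitrogen while the sulfonamide N–H directs 4 to one face, setting C17 as (R).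

Step 4
Reactants: 6 (4R)-4-{[(tert-butyldimethylsilyl)oxy]methyl}-2,4-dimethylcyclohex-2-en-1-one
Product: 7 (4R)-4-(hydroxymethyl)-2,4-dimethylcyclohex-2-en-1-one
Conditions: 48% aq. HF, MeCN, 0 °C
Reagents that add atoms: none
Why: Acidic desilylation; the enone and the quaternary centre are inert.

Step 5
Reactants: 7 (4R)-4-(hydroxymethyl)-2,4-dimethylcyclohex-2-en-1-one
Product: 8 (1R)-1,3-dimethyl-4-oxocyclohex-2-ene-1-carbaldehyde
Conditions: Dess–Martin periodinane, NaHCO3, CH2Cl2, rt
Reagents that add atoms: none
Why: Oxidation of a neopentyl primary alcohol; the aldehyde has no α hydrogen and cannot epimerise.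

Step 6
Reactants: 8 (1R)-1,3-dimethyl-4-oxocyclohex-2-ene-1-carbaldehyde; 9 vinylmagnesium bromide
Product: 10 (4R)-4-[(1S)-1-hydroxyprop-2-en-1-yl]-2,4-dimethylcyclohex-2-en-1-one
Conditions: Zn(CH=CH2)2 [from 9 and ZnCl2 (0.5 equiv), Et2O; magnesium salts precipitated with 1,4-dioxane], (−)-3-exo-(dimethylamino)isoborneol (10 mol%), toluene, 0 °C
Reagents that add atoms: none
Why: Amino-alcohol-catalysed addition of a diorganozinc to an aldehyde; the organozinc does not attack the enone. The ligand should deliver vinyl to the Si face of the formyl group, as it does with dialkylzincs, giving (22S); a C22 epimer would be a separable diastereomer.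

Step 7
Reactants: 10 (4R)-4-[(1S)-1-hydroxyprop-2-en-1-yl]-2,4-dimethylcyclohex-2-en-1-one; 11 propanoyl chloride
Product: 12 (1S)-1-[(1R)-1,3-dimethyl-4-oxocyclohex-2-en-1-yl]prop-2-en-1-yl propanoate
Conditions: Et3N, DMAP (cat.), CH2Cl2, 0 °C
Reagents that add atoms: none
Why: Acylation of a hindered secondary allylic alcohol under nucleophilic catalysis.

Step 8
Reactants: 12 (1S)-1-[(1R)-1,3-dimethyl-4-oxocyclohex-2-en-1-yl]prop-2-en-1-yl propanoate
Product: 14 C13-prenyl keto lactone (cis-fused C22-vinyl δ-lactone on ring D; C17-Me, H18, vinyl, prenyl β; C13-Me α; C14 ketone), via potassium enolate 13 (not isolated)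
Conditions: KHMDS (1.05 equiv), THF, −78 → −20 °C; then prenyl bromide, DMPU, −78 → 0 °C
Reagents that add atoms: 1-bromo-3-methylbut-2-ene, CC(C)=CCBr
Why: Tandem intramolecular Michael addition and enolate alkylation. Under equilibrating conditions the ester enolate adds 6-exo-trig to C18 from the face of its C17 tether (cis lactone, H18 β), and the resulting C13 enolate is alkylated trans to the new C18–C19 bond, as in conjugate addition–alkylation sequences. C19 forms as the epimer with methyl on the convex face or as a mixture, which is irrelevant because the centre becomes trigonal in step 14.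

Step 9
Reactants: 14 C13-prenyl keto lactone
Product: 15 C11 aldehyde (2-oxoethyl group on C13)
Conditions: O3, pyridine, CH2Cl2/MeOH, −78 °C (Sudan Red 7B end point); Me2S
Reagents that add atoms: ozone, [O-][O+]=O
Why: Ozonolysis. The electron-rich trisubstituted prenyl alkene reacts much faster than the monosubstituted vinyl group, which is deactivated by the allylic acyloxy group, so a dye end point allows selective cleavage.

Step 10
Reactants: 15 C11 aldehyde
Product: 16 C11 primary alcohol (2-hydroxyethyl group on C13)
Conditions: NaBH4, MeOH/CH2Cl2, −78 °C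
Reagents that add atoms: none
Why: Chemoselective borohydride reduction of an aldehyde beside a ketone flanked by a quaternary carbon, at low temperature.

Step 11
Reactants: 16 C11 primary alcohol
Product: 17 C11 TBS ether C14 ketone
Conditions: TBSCl, imidazole, DMF, rt
Reagents that add atoms: tert-butyldimethylsilyl chloride, CC(C)(C)[Si](C)(C)Cl
Why: Silylation of the primary alcohol, which also removes any hemiketal with the C14 ketone.

Step 12
Reactants: 17 C11 TBS ether C14 ketone
Product: 18 C14 enol triflate (C14=C15)
Conditions: KHMDS (1.05 equiv), THF, −78 °C; PhNTf2, −78 → 0 °C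
Reagents that add atoms: N-phenylbis(trifluoromethanesulfonimide), O=S(=O)(N(c1ccccc1)S(=O)(=O)C(F)(F)F)C(F)(F)F
Why: Enol triflate formation. C15 is the only enolisable position of the ketone and is far more acidic than the hindered lactone methine, so the triflate is regiodefined.

Step 13
Reactants: 18 C14 enol triflate
Product: 19 ring D-fused vinyl lactone (C14 methyl, C14=C15)
Conditions: MeMgBr, Fe(acac)3 (5 mol%), THF/NMP, −30 °C
Reagents that add atoms: methylmagnesium bromide, C[Mg]Br
Why: Iron-catalysed cross-coupling of an alkenyl triflate with a Grignard reagent, which is faster than addition to the lactone. A palladium catalyst is avoided because the lactone is an allylic ester.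

Step 14
Reactants: 19 ring D-fused vinyl lactone
Product: 22 D/E bicyclic C19 carboxylic acid (C21=C22), via silyl ketene acetal 20 (not isolated), via trimethylsilyl ester 21 (not isolated)
Conditions: KHMDS, Me3SiCl/Et3N, THF, −78 °C → rt; toluene, 100 °C; then aq. citric acid, THF
Reagents that add atoms: none
Why: Ireland–Claisen rearrangement of a lactone silyl ketene acetal; the closest known type is the contraction of six-membered vinyl lactones to cyclohexene carboxylic acids. KHMDS removes H19, the only enolisable hydrogen of 19, and Me3SiCl traps the enolate as 20. On warming, O–C22 breaks while C19–C20 forms in a concerted suprafacial [3,3] shift, and hydrolysis of silyl ester 21 gives 22. Ring E (C17, C18, C19, C20, C21, C22) closes by this pericyclic ring contraction through a boat transition state, because C18–C17 bridges C19 and C22 in a bicyclo[2.2.2]-like array and a chair is impossible. C19 is the only new stereocentre and is controlled by C22. C20 can reach C19 only from the lactone face that carries the vinyl group (the convex face, syn to H18 and the C17 methyl), and the carboxyl carbon stays where the lactone ring held it. The C19 configuration of 19 is erased in 20, so either epimer serves. The step needs the [3,3] shift to outrun elimination and C-silylation; the ring holds the vinyl group over the ketene acetal and a concerted shift tolerates the congestion around C18.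

Step 15
Reactants: 22 D/E bicyclic C19 carboxylic acid
Product: 23 methyl ester of 22
Conditions: Me3SiCHN2, toluene/MeOH, 0 °C
Reagents that add atoms: trimethylsilyldiazomethane, C[Si](C)(C)C=[N+]=[N-]
Why: O-Methylation of a hindered quaternary acid through the diazonium ion pair, with no demand on the carbonyl carbon.

Step 16
Reactants: 23 methyl ester of 22
Product: 24 C21,C22-dihydro ester (ring E saturated, C14=C15 kept)
Conditions: 2-nitrobenzenesulfonylhydrazide, Et3N, CH2Cl2, rt
Reagents that add atoms: none
Why: Diimide reduction. Concerted syn transfer of H2 to the cis-disubstituted C21=C22 bond is much faster than to the hindered trisubstituted C14=C15 bond.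

Step 17
Reactants: 24 C21,C22-dihydro ester
Product: 25 C11 alcohol
Conditions: HF·pyridine, pyridine, THF, 0 °C → rt
Reagents that add atoms: none
Why: Buffered fluoride cleavage of the primary silyl ether.

Step 18
Reactants: 25 C11 alcohol
Product: 26 C11 iodide (C14=C15 alkene)
Conditions: I2, PPh3, imidazole, CH2Cl2, 0 °C
Reagents that add atoms: iodine, II
Why: Appel-type iodination of a primary alcohol; the alkene and ester are inert.

Step 19
Reactants: 26 C11 iodide
Product: 27 C11 iodide C14 tertiary alcohol (14β-OH drawn)
Conditions: Mn(dpm)3 (10 mol%), PhSiH3, O2 (1 atm), i-PrOH/CH2Cl2, 0 °C → rt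
Reagents that add atoms: dioxygen, O=O
Why: Mukaiyama hydration. Hydrogen-atom transfer to C15 gives the tertiary C14 radical, which is trapped by O2 from the convex β face. The C14 configuration is erased in step 26, so epimer content does not matter.

Step 20
Reactants: 27 C11 iodide C14 tertiary alcohol
Product: 28 C11 iodide C14 trimethylsilyl ether
Conditions: Me3SiOTf, 2,6-lutidine, CH2Cl2, −78 °C
Reagents that add atoms: trimethylsilyl trifluoromethanesulfonate, C[Si](C)(C)OS(=O)(=O)C(F)(F)F
Why: Silylation of a hindered tertiary alcohol with a silyl triflate. It removes the acidic proton before zinc insertion and stops the 1,4-iodo alcohol from closing to an oxolane; 27 is used directly and cold.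

Step 21
Reactants: 29 1,2-dimethoxy-3-methylbenzene
Product: 30 1-iodo-3,4-dimethoxy-2-methylbenzene
Conditions: NIS, CF3CO2H (cat.), MeCN, rt
Reagents that add atoms: N-iodosuccinimide, O=C1CCC(=O)N1I
Why: Electrophilic aromatic iodination para to the unhindered methoxy group; the other methoxy group is twisted out of conjugation by its two ortho neighbours.

Step 22
Reactants: 31 pent-3-yn-1-ol
Product: 32 5-iodopent-2-yne
Conditions: I2, PPh3, imidazole, CH2Cl2, 0 °C
Reagents that add atoms: iodine, II
Why: Appel-type iodination of a primary alcohol.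

Step 23
Reactants: 32 5-iodopent-2-yne; 30 1-iodo-3,4-dimethoxy-2-methylbenzene
Product: 34 1,2-dimethoxy-3-methyl-4-(pent-3-yn-1-yl)benzene, via pent-3-ynylzinc iodide 33 (not isolated)
Conditions: 32, Zn dust, LiCl, THF, 40 °C; then 30, Pd(OAc)2 (2 mol%), SPhos (4 mol%), THF, rt → 50 °C
Reagents that add atoms: none
Why: Negishi sp3–sp2 coupling. Zinc inserts into the primary iodide and the biarylphosphine catalyst couples the ortho-substituted electron-rich aryl iodide.

Step 24
Reactants: 34 1,2-dimethoxy-3-methyl-4-(pent-3-yn-1-yl)benzene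
Product: 36 1-[(3E)-4-iodopent-3-en-1-yl]-3,4-dimethoxy-2-methylbenzene, via alkenylzirconocene chloride 35 (not isolated)
Conditions: Cp2Zr(H)Cl (2.5 equiv), THF, 50 °C; then I2, THF, 0 °C
Reagents that add atoms: iodine, II
Why: Hydrozirconation–iodination. Syn addition of Zr–H, with excess reagent equilibrating zirconium to the methyl-bearing carbon, then iodinolysis with retention, gives the (E)-2-iodoalkene with iodine trans to the chain.

Step 25
Reactants: 28 C11 iodide C14 trimethylsilyl ether; 36 1-[(3E)-4-iodopent-3-en-1-yl]-3,4-dimethoxy-2-methylbenzene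
Product: 38 cyclization precursor [(8E)-alkene; arene, C19 ester, C14 silyl ether], via alkylzinc iodide 37 (not isolated)
Conditions: 28, Zn dust, LiCl, THF, 40 °C; then 36, PdCl2(dppf) (5 mol%), THF/NMP, 50 °C
Reagents that add atoms: none
Why: Negishi sp3–sp2 coupling. The alkylzinc tolerates the ester and silyl ether, and the alkenyl iodide couples with retention, so C7 and C11 end up trans on C8=C9.

Step 26
Reactants: 38 cyclization precursor
Product: 39 unit C dimethyl ether (pentacyclic methyl 2,3-dimethoxy ester; 8α-H, 9β-Me, 13α-Me, 14β-Me, 17β-Me, 18β-H, 19-CO2Me as in 22)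
Conditions: SnCl4 (1.2 equiv), 2,6-di-tert-butyl-4-methylpyridine, CH2Cl2, −78 → −40 °C
Reagents that add atoms: none
Why: Lewis-acid-initiated cation–olefin bicyclization with Friedel–Crafts termination. Only the tertiary C14 silyl ether ionises, C8 of the (E)-alkene captures the C14 cation (ring C), and C10, para to the 3″-methoxy group, captures the C9 cation (ring B). Anti addition across the (E)-alkene in a chair sets H8 α and the C9 methyl β; attack on C14 syn to the axial C13 methyl, needed for the trans C/D fusion with the C14 methyl β, is the least secure element.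

Step 27
Reactants: 39 unit C dimethyl ether
Product: 40 unit C catechol (methyl 2,3-dihydroxy ester)
Conditions: BBr3, CH2Cl2, −78 → 0 °C
Reagents that add atoms: none
Why: Cleavage of aryl methyl ethers by boron tribromide; the neopentyl quaternary methyl ester is far slower.

Step 28
Reactants: 41 pristimerin
Product: 42 pristimerol (methyl 2,3-dihydroxy-24-nor-friedela-1,3,5(10),7-tetraen-29-oate)
Conditions: NaBH4, MeOH/THF, 0 °C, Ar
Reagents that add atoms: none
Why: 1,6-Hydride addition to C6 of the quinone methide aromatises ring A and leaves the C7=C8 alkene.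

Step 29
Reactants: 42 pristimerol
Product: 43 pristimerol bis(tert-butyldimethylsilyl) ether
Conditions: TBSCl, imidazole, DMF, rt
Reagents that add atoms: tert-butyldimethylsilyl chloride, CC(C)(C)[Si](C)(C)Cl
Why: Silylation protects the air-sensitive catechol with groups that are later removed by fluoride without touching a benzylic ether.

Step 30
Reactants: 43 pristimerol bis(tert-butyldimethylsilyl) ether
Product: 45 7α-hydroxy-7,8-dihydro derivative of 43 (8α-H), via C7 alkylborane 44 (not isolated)
Conditions: BH3·THF, THF, 0 → 40 °C; then Me3NO·2H2O, 65 °C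
Reagents that add atoms: trimethylamine N-oxide, C[N+](C)(C)[O-]
Why: Hydroboration–oxidation. Boron adds to C7 and hydrogen to C8 in a syn fashion from the α face, because the β face of C7 is flanked by the axial methyl groups on C9 and C14. The amine oxide oxidises the C–B bond with retention under neutral conditions that spare the aryl silyl ethers.

Step 31
Reactants: 45 7α-hydroxy-7,8-dihydro derivative of 43
Product: 46 7-oxo-7,8-dihydropristimerol bis(tert-butyldimethylsilyl) ether (8α-H)
Conditions: Dess–Martin periodinane, NaHCO3, CH2Cl2, rt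
Reagents that add atoms: none
Why: Oxidation of a secondary alcohol under buffered conditions that do not epimerise C8.

Step 32
Reactants: 46 7-oxo-7,8-dihydropristimerol bis(tert-butyldimethylsilyl) ether
Product: 48 6α-bromo-7-oxo derivative of 46, via trimethylsilyl enol ether 47 (not isolated)
Conditions: LiHMDS, Me3SiCl, THF, −78 °C; then NBS, −78 → 0 °C
Reagents that add atoms: N-bromosuccinimide, O=C1CCC(=O)N1Br
Why: α-Bromination through the silyl enol ether. Enolisation goes to the benzylic C6 methylene and not to the hindered C8 methine. Bromination of the enol ether avoids ring bromination of the electron-rich arene and enters axially from the α face.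

Step 33
Reactants: 48 6α-bromo-7-oxo derivative of 46; 40 unit C catechol
Product: 49 6′β-aryloxy-7′-oxo B–C ether (O2″ of unit C on C6′; free 3″-OH, may sit as the 7′-hemiketal)
Conditions: K2CO3, acetone, rt, Ar
Reagents that add atoms: none
Why: SN2 displacement of an α-bromo ketone by a phenoxide. The oxygen next to the unsubstituted C1″ is the less hindered and should attack C6′, while O3″, flanked by the C4″ methyl, is left for the ring closure; the C6′ configuration does not matter because it is erased in step 34.

Step 34
Reactants: 49 6′β-aryloxy-7′-oxo B–C ether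
Product: 50 B–C 1,4-benzodioxin (C6′=C7′ enediol diether)
Conditions: TsOH·H2O (cat.), 4 Å MS, toluene, 80 °C
Reagents that add atoms: none
Why: Acid-catalysed cyclodehydration of an α-(2-hydroxyaryloxy) ketone to a 1,4-benzodioxin through its hemiketal, which removes both junction stereocentres for a controlled reduction.

Step 35
Reactants: 50 B–C 1,4-benzodioxin
Product: 51 B–C dimer bis(tert-butyldimethylsilyl) ether (cis-dioxane, 6′β-O, 7′β-O, 8′α-H)
Conditions: Et3SiH, CF3CO2H, CH2Cl2, −40 → 0 °C
Reagents that add atoms: none
Why: Ionic hydrogenation of a cyclic enol ether. Protonation at C7′ gives the C6′ oxocarbenium ion, which is also benzylic; the proton enters from the α face because the β face of C7′ is flanked by the axial C9′ and C14′ methyl groups, the situation of C11 in 11-oxo steroids. Hydride then adds to C6′ from the α face, the only one that keeps the dioxane cis-fused to the axial C7′–O bond, so both hydrogens are α and both oxygens β.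

Step 36
Reactants: 51 B–C dimer bis(tert-butyldimethylsilyl) ether
Product: 52 B–C dimer catechol
Conditions: HF·pyridine, pyridine, THF, 0 °C
Reagents that add atoms: none
Why: Buffered fluoride cleavage of aryl silyl ethers; the esters and the benzylic ether are untouched.

Step 37
Reactants: 52 B–C dimer catechol; 41 pristimerin
Product: 54 CNP0039487.1, via B–C o-quinone 53 (not isolated)
Conditions: Ag2O, 41 (3 equiv), CH2Cl2, 0 °C → rt, dark
Reagents that add atoms: none
Why: Inverse-demand hetero-Diels–Alder reaction of an o-quinone (O=C–C=O as heterodiene) with the enol double bond C3=C4 of the hydroxy quinone methide, the union proposed for the biogenesis of celastroid dimers. Ag2O oxidises only the catechol, and excess 41 should trap 53 before it tautomerises. The step needs C4 to bond to O3′, C3 to O2′, and approach on the α face of 41, away from the C9 and C14 methyl groups, which leaves the hemiketal OH and the C4 methyl β.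

## Compound list

1 | methyl 3-hydroxy-2-methylpropanoate (racemic) | COC(=O)C(C)CO | starting material
2 | methyl 3-[(tert-butyldimethylsilyl)oxy]-2-methylpropanoate | COC(=O)C(C)CO[Si](C)(C)C(C)(C)C | intermediate
3 | 3-[(tert-butyldimethylsilyl)oxy]-2-methylpropanal | O=CC(C)CO[Si](C)(C)C(C)(C)C | intermediate
4 | ethyl vinyl ketone (pent-1-en-3-one) | CCC(=O)C=C | starting material
5 | (2S)-2-{[(tert-butyldimethylsilyl)oxy]methyl}-2-methyl-5-oxoheptanal | O=C[C@](C)(CO[Si](C)(C)C(C)(C)C)CCC(=O)CC | intermediate (not isolated)
6 | (4R)-4-{[(tert-butyldimethylsilyl)oxy]methyl}-2,4-dimethylcyclohex-2-en-1-one | O=C1CC[C@@](C)(CO[Si](C)(C)C(C)(C)C)C=C1C | intermediate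
7 | (4R)-4-(hydroxymethyl)-2,4-dimethylcyclohex-2-en-1-one | O=C1CC[C@@](C)(CO)C=C1C | intermediate
8 | (1R)-1,3-dimethyl-4-oxocyclohex-2-ene-1-carbaldehyde | O=C1CC[C@@](C)(C=O)C=C1C | intermediate
9 | vinylmagnesium bromide | C=C[Mg]Br | starting material
10 | (4R)-4-[(1S)-1-hydroxyprop-2-en-1-yl]-2,4-dimethylcyclohex-2-en-1-one | O=C1CC[C@@](C)([C@@H](O)C=C)C=C1C | intermediate
11 | propanoyl chloride | CCC(Cl)=O | starting material
12 | (1S)-1-[(1R)-1,3-dimethyl-4-oxocyclohex-2-en-1-yl]prop-2-en-1-yl propanoate | O=C1CC[C@@](C)([C@@H](OC(=O)CC)C=C)C=C1C | intermediate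
13 | potassium C13=C14 enolate of the cis-fused vinyl lactone | [K+].[O-]C1=C(C)[C@H]2[C@](C)([C@H](C=C)OC(=O)[C@@H]2C)CC1 | intermediate (not isolated)
14 | C13-prenyl keto lactone: cis-fused 1-ethenyl-4,5,8a-trimethyl-5-(3-methylbut-2-en-1-yl)hexahydro-1H-isochromene-3,6-dione (C17-Me, H18, vinyl, prenyl β; C13-Me α; C19-Me exo) | CC(C)=CC[C@@]1(C)[C@H]2[C@](C)([C@H](C=C)OC(=O)[C@@H]2C)CCC1=O | intermediate
15 | C11 aldehyde (2-oxoethyl in place of prenyl in 14) | O=CC[C@@]1(C)[C@H]2[C@](C)([C@H](C=C)OC(=O)[C@@H]2C)CCC1=O | intermediate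
16 | C11 alcohol (2-hydroxyethyl in place of prenyl in 14) | OCC[C@@]1(C)[C@H]2[C@](C)([C@H](C=C)OC(=O)[C@@H]2C)CCC1=O | intermediate
17 | C11 tert-butyldimethylsilyl ether C14 ketone | CC(C)(C)[Si](C)(C)OCC[C@@]1(C)[C@H]2[C@](C)([C@H](C=C)OC(=O)[C@@H]2C)CCC1=O | intermediate
18 | C14 enol triflate (C14=C15) of 17 | CC(C)(C)[Si](C)(C)OCC[C@@]1(C)[C@H]2[C@](C)([C@H](C=C)OC(=O)[C@@H]2C)CC=C1OS(=O)(=O)C(F)(F)F | intermediate
19 | ring D-fused vinyl lactone (C14-Me, C14=C15; precursor of the key step) | CC(C)(C)[Si](C)(C)OCC[C@@]1(C)[C@H]2[C@](C)([C@H](C=C)OC(=O)[C@@H]2C)CC=C1C | intermediate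
20 | trimethylsilyl ketene acetal of 19 | CC(C)(C)[Si](C)(C)OCC[C@@]1(C)[C@H]2[C@](C)([C@H](C=C)OC(O[Si](C)(C)C)=C2C)CC=C1C | intermediate (not isolated)
21 | trimethylsilyl ester of 22 | CC(C)(C)[Si](C)(C)OCC[C@@]1(C)[C@H]2[C@](C)(C=CC[C@@]2(C)C(=O)O[Si](C)(C)C)CC=C1C | intermediate (not isolated)
22 | D/E bicyclic C19 carboxylic acid (C21=C22, C14=C15; product of the key step) | CC(C)(C)[Si](C)(C)OCC[C@@]1(C)[C@H]2[C@](C)(C=CC[C@@]2(C)C(=O)O)CC=C1C | intermediate
23 | methyl ester of 22 | CC(C)(C)[Si](C)(C)OCC[C@@]1(C)[C@H]2[C@](C)(C=CC[C@@]2(C)C(=O)OC)CC=C1C | intermediate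
24 | C21,C22-dihydro methyl ester | CC(C)(C)[Si](C)(C)OCC[C@@]1(C)[C@H]2[C@](C)(CCC[C@@]2(C)C(=O)OC)CC=C1C | intermediate
25 | C11 alcohol of the D/E ester | OCC[C@@]1(C)[C@H]2[C@](C)(CCC[C@@]2(C)C(=O)OC)CC=C1C | intermediate
26 | C11 iodide of the D/E ester (C14=C15) | ICC[C@@]1(C)[C@H]2[C@](C)(CCC[C@@]2(C)C(=O)OC)CC=C1C | intermediate
27 | C11 iodide C14 tertiary alcohol (14β-OH drawn) | ICC[C@@]1(C)[C@H]2[C@](C)(CCC[C@@]2(C)C(=O)OC)CC[C@@]1(C)O | intermediate
28 | C11 iodide C14 trimethylsilyl ether | ICC[C@@]1(C)[C@H]2[C@](C)(CCC[C@@]2(C)C(=O)OC)CC[C@@]1(C)O[Si](C)(C)C | intermediate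
29 | 1,2-dimethoxy-3-methylbenzene | COc1cccc(C)c1OC | starting material
30 | 1-iodo-3,4-dimethoxy-2-methylbenzene | COc1ccc(I)c(C)c1OC | intermediate
31 | pent-3-yn-1-ol | CC#CCCO | starting material
32 | 5-iodopent-2-yne | CC#CCCI | intermediate
33 | pent-3-yn-1-ylzinc iodide | CC#CCC[Zn]I | intermediate (not isolated)
34 | 1,2-dimethoxy-3-methyl-4-(pent-3-yn-1-yl)benzene | CC#CCCc1ccc(OC)c(OC)c1C | intermediate
35 | (E)-alkenylzirconocene chloride from 34 (Zr on the methyl-bearing carbon) | C/C(=C\CCc1ccc(OC)c(OC)c1C)[Zr](Cl)(C1C=CC=C1)C1C=CC=C1 | intermediate (not isolated)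
36 | 1-[(3E)-4-iodopent-3-en-1-yl]-3,4-dimethoxy-2-methylbenzene | C/C(I)=C\CCc1ccc(OC)c(OC)c1C | intermediate
37 | alkylzinc iodide from 28 | I[Zn]CC[C@@]1(C)[C@H]2[C@](C)(CCC[C@@]2(C)C(=O)OC)CC[C@@]1(C)O[Si](C)(C)C | intermediate (not isolated)
38 | cyclization precursor: D/E ester with C14 silyl ether and (8E)-aryl alkenyl chain on C12 | COc1ccc(CC/C=C(\C)CC[C@@]2(C)[C@H]3[C@](C)(CCC[C@@]3(C)C(=O)OC)CC[C@@]2(C)O[Si](C)(C)C)c(C)c1OC | intermediate
39 | unit C dimethyl ether (pentacyclic methyl 2,3-dimethoxy ester) | COc1cc2c(c(C)c1OC)CC[C@H]3[C@@]2(C)CC[C@@]4(C)[C@H]5[C@](C)(CCC[C@@]5(C)C(=O)OC)CC[C@]34C | intermediate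
40 | unit C catechol | Oc1cc2c(c(C)c1O)CC[C@H]3[C@@]2(C)CC[C@@]4(C)[C@H]5[C@](C)(CCC[C@@]5(C)C(=O)OC)CC[C@]34C | intermediate
41 | pristimerin | COC(=O)[C@]1(C)CC[C@]2(C)CC[C@]3(C)C4=CC=C5C(C)=C(O)C(=O)C=C5[C@]4(C)CC[C@@]3(C)[C@@H]2C1 | starting material
42 | pristimerol | Oc1cc2c(c(C)c1O)CC=C3[C@@]2(C)CC[C@@]4(C)[C@@H]5C[C@](C)(C(=O)OC)CC[C@]5(C)CC[C@]34C | intermediate
43 | pristimerol bis(tert-butyldimethylsilyl) ether | CC(C)(C)[Si](C)(C)Oc1cc2c(c(C)c1O[Si](C)(C)C(C)(C)C)CC=C3[C@@]2(C)CC[C@@]4(C)[C@@H]5C[C@](C)(C(=O)OC)CC[C@]5(C)CC[C@]34C | intermediate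
44 | C7α alkylborane from 43 (8α-H) | CC(C)(C)[Si](C)(C)Oc1cc2c(c(C)c1O[Si](C)(C)C(C)(C)C)C[C@@H](B)[C@H]3[C@@]2(C)CC[C@@]4(C)[C@@H]5C[C@](C)(C(=O)OC)CC[C@]5(C)CC[C@]34C | intermediate (not isolated)
45 | 7α-hydroxy-7,8-dihydropristimerol bis(tert-butyldimethylsilyl) ether (8α-H) | CC(C)(C)[Si](C)(C)Oc1cc2c(c(C)c1O[Si](C)(C)C(C)(C)C)C[C@@H](O)[C@H]3[C@@]2(C)CC[C@@]4(C)[C@@H]5C[C@](C)(C(=O)OC)CC[C@]5(C)CC[C@]34C | intermediate
46 | 7-oxo-7,8-dihydropristimerol bis(tert-butyldimethylsilyl) ether (8α-H) | CC(C)(C)[Si](C)(C)Oc1cc2c(c(C)c1O[Si](C)(C)C(C)(C)C)CC(=O)[C@H]3[C@@]2(C)CC[C@@]4(C)[C@@H]5C[C@](C)(C(=O)OC)CC[C@]5(C)CC[C@]34C | intermediate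
47 | C6=C7 trimethylsilyl enol ether of 46 | CC(C)(C)[Si](C)(C)Oc1cc2c(c(C)c1O[Si](C)(C)C(C)(C)C)C=C(O[Si](C)(C)C)[C@H]3[C@@]2(C)CC[C@@]4(C)[C@@H]5C[C@](C)(C(=O)OC)CC[C@]5(C)CC[C@]34C | intermediate (not isolated)
48 | 6α-bromo-7-oxo-7,8-dihydropristimerol bis(tert-butyldimethylsilyl) ether | CC(C)(C)[Si](C)(C)Oc1cc2c(c(C)c1O[Si](C)(C)C(C)(C)C)[C@@H](Br)C(=O)[C@H]3[C@@]2(C)CC[C@@]4(C)[C@@H]5C[C@](C)(C(=O)OC)CC[C@]5(C)CC[C@]34C | intermediate
49 | 6′β-aryloxy-7′-oxo B–C ether (C6′–O2″; free 3″-OH) | CC(C)(C)[Si](C)(C)Oc1cc2c(c(C)c1O[Si](C)(C)C(C)(C)C)[C@H](Oc6cc7c(c(C)c6O)CC[C@H]9[C@@]7(C)CC[C@@]7(C)[C@H]6[C@](C)(CCC[C@@]6(C)C(=O)OC)CC[C@]97C)C(=O)[C@H]3[C@@]2(C)CC[C@@]4(C)[C@@H]5C[C@](C)(C(=O)OC)CC[C@]5(C)CC[C@]34C | intermediate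
50 | B–C 1,4-benzodioxin (C6′=C7′; C6′–O2″, C7′–O3″) | CC(C)(C)[Si](C)(C)Oc1cc2c(c(C)c1O[Si](C)(C)C(C)(C)C)C(Oc6cc7c(c(C)c6O8)CC[C@H]9[C@@]7(C)CC[C@@]7(C)[C@H]6[C@](C)(CCC[C@@]6(C)C(=O)OC)CC[C@]97C)=C8[C@H]3[C@@]2(C)CC[C@@]4(C)[C@@H]5C[C@](C)(C(=O)OC)CC[C@]5(C)CC[C@]34C | intermediate
51 | B–C dimer bis(tert-butyldimethylsilyl) ether (cis-dioxane; 6′β-O, 7′β-O, 8′α-H) | CC(C)(C)[Si](C)(C)Oc1cc2c(c(C)c1O[Si](C)(C)C(C)(C)C)[C@H](Oc6cc7c(c(C)c6O8)CC[C@H]9[C@@]7(C)CC[C@@]7(C)[C@H]6[C@](C)(CCC[C@@]6(C)C(=O)OC)CC[C@]97C)[C@H]8[C@H]3[C@@]2(C)CC[C@@]4(C)[C@@H]5C[C@](C)(C(=O)OC)CC[C@]5(C)CC[C@]34C | intermediate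
52 | B–C dimer catechol | Oc1cc2c(c(C)c1O)[C@H](Oc6cc7c(c(C)c6O8)CC[C@H]9[C@@]7(C)CC[C@@]7(C)[C@H]6[C@](C)(CCC[C@@]6(C)C(=O)OC)CC[C@]97C)[C@H]8[C@H]3[C@@]2(C)CC[C@@]4(C)[C@@H]5C[C@](C)(C(=O)OC)CC[C@]5(C)CC[C@]34C | intermediate
53 | B–C dimer 2′,3′-o-quinone | O=C1C=C2C(=C(C)C1=O)[C@H](Oc6cc7c(c(C)c6O8)CC[C@H]9[C@@]7(C)CC[C@@]7(C)[C@H]6[C@](C)(CCC[C@@]6(C)C(=O)OC)CC[C@]97C)[C@H]8[C@H]3[C@@]2(C)CC[C@@]4(C)[C@@H]5C[C@](C)(C(=O)OC)CC[C@]5(C)CC[C@]34C | intermediate (not isolated)
54 | CNP0039487.1 | COC(=O)[C@]1(C)CC[C@]2(C)CC[C@]3(C)C4=CC=C5C(=CC(=O)[C@@]6(O)Oc7cc8c(c(C)c7O[C@@]56C)[C@@H]5Oc6cc7c(c(C)c6O[C@@H]5[C@H]5[C@@]8(C)CC[C@@]6(C)[C@@H]8C[C@](C)(C(=O)OC)CC[C@]8(C)CC[C@]56C)CC[C@H]5[C@@]7(C)CC[C@@]6(C)[C@H]7[C@](C)(CCC[C@@]7(C)C(=O)OC)CC[C@]56C)[C@]4(C)CC[C@@]3(C)[C@@H]2C1 | target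

## Step count and least certain steps

Total: 37 steps. Longest linear sequence: 28 steps (steps 1–20, 25–27 and 33–37).

**Step 14 (key step).** The likely failure is slow or incomplete enolisation of the hindered C19 methine, followed by loss of the ketene acetal through C-silylation or hydrolysis before it can pass through the strained boat transition state. Fallback, from 19 back to 23: the lactone is opened with methoxide in methanol and the freed C22 alcohol is trapped with methyl chloroformate to give the methyl ester allylic methyl carbonate F1. The ester enolate of F1 (LiHMDS, ZnCl2) is then allylated intramolecularly at C20 under zerovalent palladium catalysis (Pd(PPh3)4). Ionisation with inversion and attack anti to palladium reproduce the facial sense of the [3,3] shift at the allyl unit. The C19 configuration is no longer fixed by a ring and would have to be checked.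

**Step 8.** The likely failure is enolate formation at C15 of the ketone in place of the ester, leading to acyl migration from oxygen to C15, or alkylation at C15 after proton exchange. Fallback, from 10 back to 14: 10 is acylated with 2-bromopropanoyl bromide to give the 2-bromopropanoate F2. A tin hydride radical chain (Bu3SnH, AIBN) closes the lactone by 6-exo-trig addition of the ester radical to C18, giving the keto lactone F3 with hydrogen on C13. The more substituted enolate of F3, formed under equilibrating conditions (KH, THF), is then prenylated trans to C19 to give 14.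

**Step 26.** The likely failures are capture of the C14 cation on the wrong face (cis C/D fusion), a 1,2-methyl shift from C13 to C14, and proton loss. Fallback, from 26 back to 39: epoxidation of 26 with mCPBA on the convex face gives the 14β,15β-epoxy iodide F4. Negishi coupling of F4 with 36, as in step 25, gives the epoxy polyene F5. MeAlCl2 opens the epoxide with backside attack of C8 on C14, so the epoxide face alone fixes C14, and gives the 15β-hydroxy pentacycle F6. Its S-methyl xanthate F7 is reduced with Bu3SnH (Barton–McCombie deoxygenation) to 39.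

**Step 35.** The likely failures are loss of facial control in the protonation of C7′ or in the hydride transfer to C6′, and acid ionisation of the benzylic C6′–O bond. Fallback, from 45 back to 51: dehydration of 45 with the Burgess reagent gives the C6′=C7′ styrene F8. OsO4 with N-methylmorpholine N-oxide adds on the open α face to give the 6′α,7′α-diol F9. Sulfonyldiimidazole with DBU converts F9 into the cyclic sulfate F10. Catechol 40 with Cs2CO3 in DMF then displaces both C–O bonds of F10 with inversion, first at the benzylic C6′ by the less hindered O2″ and then at C7′, to give 51. The stereochemistry rests on two SN2 inversions and not on hydrogen delivery.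

**Step 37.** The likely failures are tautomerisation of o-quinone 53 to a quinone methide by loss of H6′ before the cycloaddition, and poor discrimination between the two faces of 41 or between the two quinone oxygens. Fallback, from 41 back to 54: 41 is silylated (Et3SiCl, imidazole) to pristimerin 3-O-triethylsilyl ether F11. This is a more electron-rich and bulkier dienophile, which should react faster with 53 (generated from 52 as in step 37) and be more face-selective. It gives the 3-O-triethylsilyl ketal of the trimer F12, and HF·pyridine converts F12 into 54.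

## Further compounds

F1 | step 14 | methyl ester allylic methyl carbonate from ring-opened 19 | CC(C)(C)[Si](C)(C)OCC[C@@]1(C)[C@H]([C@@H](C)C(=O)OC)[C@](C)([C@H](C=C)OC(=O)OC)CC=C1C
F2 | step 8 | (1S)-1-[(1R)-1,3-dimethyl-4-oxocyclohex-2-en-1-yl]prop-2-en-1-yl 2-bromopropanoate | O=C1CC[C@@](C)([C@@H](OC(=O)C(C)Br)C=C)C=C1C
F3 | step 8 | cis-fused vinyl keto lactone with hydrogen on C13 (C13 epimers) | CC1[C@H]2[C@](C)([C@H](C=C)OC(=O)[C@@H]2C)CCC1=O
F4 | step 26 | 14β,15β-epoxy C11 iodide of the D/E ester | ICC[C@@]1(C)[C@H]2[C@](C)(CCC[C@@]2(C)C(=O)OC)C[C@H]3O[C@@]13C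
F5 | step 26 | 14β,15β-epoxy polyene (epoxide analogue of 38) | COc1ccc(CC/C=C(\C)CC[C@@]2(C)[C@H]3[C@](C)(CCC[C@@]3(C)C(=O)OC)C[C@H]4O[C@@]24C)c(C)c1OC
F6 | step 26 | 15β-hydroxy derivative of 39 | COc1cc2c(c(C)c1OC)CC[C@H]3[C@@]2(C)CC[C@@]4(C)[C@H]5[C@](C)(CCC[C@@]5(C)C(=O)OC)C[C@@H](O)[C@]34C
F7 | step 26 | S-methyl xanthate of F6 | COc1cc2c(c(C)c1OC)CC[C@H]3[C@@]2(C)CC[C@@]4(C)[C@H]5[C@](C)(CCC[C@@]5(C)C(=O)OC)C[C@@H](OC(=S)SC)[C@]34C
F8 | step 35 | C6=C7 styrene of unit B, bis(tert-butyldimethylsilyl) ether (8α-H) | CC(C)(C)[Si](C)(C)Oc1cc2c(c(C)c1O[Si](C)(C)C(C)(C)C)C=C[C@H]3[C@@]2(C)CC[C@@]4(C)[C@@H]5C[C@](C)(C(=O)OC)CC[C@]5(C)CC[C@]34C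
F9 | step 35 | 6α,7α-diol from F8 | CC(C)(C)[Si](C)(C)Oc1cc2c(c(C)c1O[Si](C)(C)C(C)(C)C)[C@@H](O)[C@@H](O)[C@H]3[C@@]2(C)CC[C@@]4(C)[C@@H]5C[C@](C)(C(=O)OC)CC[C@]5(C)CC[C@]34C
F10 | step 35 | 6α,7α-cyclic sulfate from F9 | CC(C)(C)[Si](C)(C)Oc1cc2c(c(C)c1O[Si](C)(C)C(C)(C)C)[C@H]6OS(=O)(=O)O[C@H]6[C@H]3[C@@]2(C)CC[C@@]4(C)[C@@H]5C[C@](C)(C(=O)OC)CC[C@]5(C)CC[C@]34C
F11 | step 37 | pristimerin 3-O-triethylsilyl ether | COC(=O)[C@]1(C)CC[C@]2(C)CC[C@]3(C)C4=CC=C5C(C)=C(O[Si](CC)(CC)CC)C(=O)C=C5[C@]4(C)CC[C@@]3(C)[C@@H]2C1
F12 | step 37 | 3-O-triethylsilyl ketal of 54 | COC(=O)[C@]1(C)CC[C@]2(C)CC[C@]3(C)C4=CC=C5C(=CC(=O)[C@@]6(O[Si](CC)(CC)CC)Oc7cc8c(c(C)c7O[C@@]56C)[C@@H]5Oc6cc7c(c(C)c6O[C@@H]5[C@H]5[C@@]8(C)CC[C@@]6(C)[C@@H]8C[C@](C)(C(=O)OC)CC[C@]8(C)CC[C@]56C)CC[C@H]5[C@@]7(C)CC[C@@]6(C)[C@H]7[C@](C)(CCC[C@@]7(C)C(=O)OC)CC[C@]56C)[C@]4(C)CC[C@@]3(C)[C@@H]2C1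
A1 | alternative 1 | 16-oxo saturated catechol dimethyl ether of the C20-ester unit | COc1cc2c(c(C)c1OC)CC[C@H]3[C@@]2(C)CC[C@@]4(C)[C@@H]5C[C@](C)(C(=O)OC)CC[C@]5(C)C(=O)C[C@]34C
A2 | alternative 2 | 2-(trimethylsilyloxy)buta-1,3-diene | C=CC(=C)O[Si](C)(C)C
A3 | alternative 2 | 2-methoxy-5-methyl-1,4-benzoquinone | COC1=CC(=O)C(C)=CC1=O
A4 | alternative 2 | cis-fused D/E enedione silyl enol ether | COC1=CC(=O)[C@@]2(C)CC=C(O[Si](C)(C)C)C[C@H]2C1=O
A5 | alternative 3 | 6″-oxo B–C benzodioxane dimer bis(methoxymethyl) ether | COCOc1cc2c(c(C)c1OCOC)[C@@H]3Oc4cc5c(c(C)c4O[C@@H]3[C@H]6[C@@]2(C)CC[C@@]7(C)[C@@H]8C[C@](C)(C(=O)OC)CC[C@]8(C)CC[C@]67C)C(=O)C[C@H]1[C@@]5(C)CC[C@@]2(C)[C@H]3[C@](C)(CCC[C@@]3(C)C(=O)OC)CC[C@]12C
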